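**Retrosynthetic overview**
1. Target 24 ⇐ global deprotection of 22 ⇐ Yamaguchi esterification of the acrylic acid of the butenolide half 18 with the primary hydroxyl of the diol half 20. Both halves have the same absolute configuration and are cut back to one monomer, acid 16.
2. Butenolide half: the lactone ring (ring C, fused to cyclohexene ring B) is closed last at its O–CH2 bond by aerobic palladium-catalysed dehydrogenative lactonisation of 16. The enabling feature is that the lactone CH2 (C3) hangs on ring carbon C3a, directly next to C7a, which carries the carbonyl; 16 is therefore a 3-alkenoic acid with CO2H on one ring carbon, an exocyclic C=CH2 on the next, and an axial tertiary allylic C–H between them.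
3. Diol half: the tert-butyl ester 19 of the same monomer; OsO4 on the same exocyclic alkene from the equatorial face sets the tertiary carbinol.
4. Monomer 16 ⇐ (R)-cryptone 4 by tandem vinyl-cuprate addition/formaldehyde aldol (three contiguous all-trans centres), ozonolysis/Wittig (side chain), methylenation and oxidation; 4 ⇐ 3-methylbutanal + methyl vinyl ketone.
5. Ring order: the carbocycle (step 2, serves both halves), then the butenolide ring of one half (step 11).

Key step: step 11

Remark on the chemistry: the (R)-prolinol ether in step 1 is assumed to shield the same enamine face as in its additions to nitroalkenes, which gives (R)-3; if the sense were opposite, its enantiomer would be used.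

Step 1
Reactants: 1 3-methylbutanal; 2 but-3-en-2-one (methyl vinyl ketone)
Product: 3 (R)-2-isopropyl-5-oxohexanal
Conditions: (R)-2-[methoxy(diphenyl)methyl]pyrrolidine (5 mol%), ethyl 3,4-dihydroxybenzoate (20 mol%), neat, 4 °C
Reagents that add atoms: none
Why: Enamine-catalysed Michael addition; the enamine of 1 should add to the enone from the face not shielded by the diarylmethyl group, which sets the (R)-centre.

Step 2
Reactants: 3 (R)-2-isopropyl-5-oxohexanal
Product: 4 (R)-4-isopropylcyclohex-2-en-1-one ((R)-cryptone)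
Conditions: LiOH (0.1 equiv), iPrOH, rt
Reagents that add atoms: none
Why: Intramolecular aldol condensation of the methyl ketone onto the aldehyde (Robinson-type ring closure) should outrun epimerisation of the α-centre, which then sits as the γ-carbon of the enone.

Step 3
Reactants: 4 (R)-cryptone
Product: 6 (2R,3R,4R)-2-(hydroxymethyl)-4-isopropyl-3-vinylcyclohexan-1-one, via bromomagnesium enolate 5 (not isolated)
Conditions: CH2=CHMgBr (1.5 equiv), CuBr·SMe2 (10 mol%), THF, −78 → −40 °C; then HCHO gas (from paraformaldehyde), −78 °C; aq. NH4Cl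
Reagents that add atoms: vinylmagnesium bromide, C=C[Mg]Br; formaldehyde, C=O
Why: Copper-catalysed conjugate addition anti to the isopropyl group, then aldol trapping of the regiodefined enolate with formaldehyde anti to the new vinyl group (tandem 1,4-addition–aldol), should give the all-trans ketone, whose α-centre is also the thermodynamic (equatorial) one.

Step 4
Reactants: 6 (2R,3R,4R)-2-(hydroxymethyl)-4-isopropyl-3-vinylcyclohexan-1-one
Product: 7 (2R,3R,4R)-2-[(tert-butyldimethylsilyloxy)methyl]-4-isopropyl-3-vinylcyclohexan-1-one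
Conditions: TBSCl, imidazole, CH2Cl2, 0 °C → rt
Reagents that add atoms: tert-butyldimethylsilyl chloride, CC(C)(C)[Si](C)(C)Cl
Why: Silylation of the primary alcohol blocks retro-aldol cleavage and dehydration of the β-hydroxy ketone.

Step 5
Reactants: 7 silyl ether
Product: 9 all-trans 2-[(tert-butyldimethylsilyloxy)methyl]-6-isopropyl-3-oxocyclohexane-1-carbaldehyde, via secondary ozonide 8 (not isolated)
Conditions: O3, CH2Cl2, −78 °C; then Me2S, −78 °C → rt
Reagents that add atoms: ozone, O=[O+][O-]
Why: Ozonolysis with reductive work-up; the vinyl group is the only alkene, and the formyl group keeps the equatorial position trans to both neighbours.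

Step 6
Reactants: 10 tert-butyl (triphenylphosphoranylidene)acetate (2 equiv)
Product: 12 tert-butyl 3-(triisopropylsilyloxy)-2-(triphenylphosphoranylidene)propanoate, via phosphonium chloride 11 (not isolated)
Conditions: iPr3SiOCH2Cl (1 equiv), CH2Cl2, 0 °C → rt; filtration from the phosphonium salt
Reagents that add atoms: (chloromethoxy)triisopropylsilane, ClCO[Si](C(C)C)(C(C)C)C(C)C
Why: C-alkylation of the stabilised ylide by the reactive chloromethyl ether, followed by transylidation with the second equivalent of 10.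

Step 7
Reactants: 9 keto aldehyde; 12 substituted ylide
Product: 13 tert-butyl (E)-3-{all-trans-2-[(tert-butyldimethylsilyloxy)methyl]-6-isopropyl-3-oxocyclohexyl}-2-[(triisopropylsilyloxy)methyl]acrylate
Conditions: toluene, 90 °C
Reagents that add atoms: none
Why: Wittig olefination with an α,α-disubstituted stabilised ylide should place the ester trans to the ring (E) and leave the hindered ketone untouched.

Step 8
Reactants: 13 keto enoate
Product: 14 tert-butyl (E)-3-{all-trans-2-[(tert-butyldimethylsilyloxy)methyl]-6-isopropyl-3-methylidenecyclohexyl}-2-[(triisopropylsilyloxy)methyl]acrylate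
Conditions: Ph3PCH3Br, KOtBu, THF, 0 °C → rt
Reagents that add atoms: methyltriphenylphosphonium bromide, C[P+](c1ccccc1)(c1ccccc1)c1ccccc1.[Br-]
Why: Wittig methylenation of the ketone; the trisubstituted tert-butyl acrylate is a poor acceptor for the ylide, and the α-centre already holds its equatorial configuration.

Step 9
Reactants: 14 bis-silyl ether
Product: 15 tert-butyl (E)-3-[all-trans-2-(hydroxymethyl)-6-isopropyl-3-methylidenecyclohexyl]-2-[(triisopropylsilyloxy)methyl]acrylate
Conditions: camphorsulfonic acid (10 mol%), MeOH/CH2Cl2, 0 °C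
Reagents that add atoms: none
Why: Acid-catalysed methanolysis should cleave the primary TBS ether much faster than the bulkier TIPS ether.

Step 10
Reactants: 15 homoallylic alcohol
Product: 16 all-trans 2-{(E)-3-tert-butoxy-3-oxo-2-[(triisopropylsilyloxy)methyl]prop-1-enyl}-3-isopropyl-6-methylidenecyclohexane-1-carboxylic acid (monomer acid)
Conditions: TEMPO (20 mol%), PhI(OAc)2 (2.2 equiv), MeCN/H2O 1:1, rt
Reagents that add atoms: water, O
Why: Oxoammonium (TEMPO) oxidation of the primary alcohol through the aldehyde hydrate to the acid under near-neutral conditions, which should spare the exocyclic alkene and the α-centre.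

Step 11
Reactants: 16 monomer acid
Product: 17 tert-butyl (E)-3-(trans-6-isopropyl-1-oxo-1,3,4,5,6,7-hexahydro-2-benzofuran-7-yl)-2-[(triisopropylsilyloxy)methyl]acrylate
Conditions: Pd(OAc)2 (10 mol%), NaOAc (2 equiv), DMSO, O2 (1 atm), 40 °C
Reagents that add atoms: none
Why: The carboxylate of 16 binds Pd(OAc)2 and the exocyclic alkene coordinates to divalent palladium; either anti attack of the carboxylate oxygen on the terminal CH2 followed by syn β-hydride elimination of the axial tertiary C–H next to the carbonyl, or cleavage of that same allylic C–H to a π-allyl complex followed by C–O bond formation at the CH2 terminus, gives the conjugated butenolide, and the palladium hydride is reoxidised by O2. The closest known reaction type is the aerobic Pd(OAc)2/DMSO cyclisation of 3-alkenoic acids to 2(5H)-furanones (oxidative lactonisation of alkenoic acids). The one ring closed is the five-membered lactone, by 5-endo O–C closure onto the exocyclic methylene; no new stereocentre arises, and the carboxyl-bearing centre becomes sp2. The step needs attack at CH2 rather than at the ring carbon and delivery of the alkene into conjugation: attack at the ring carbon would give a four-membered β-lactone, a lactone bridging across the ring would force all three ring substituents axial, and any β,γ-unsaturated lactone should isomerise to 17 under NaOAc. The trisubstituted acrylate is too electron-poor and hindered to compete, and the silyl ether and tert-butyl ester are inert to these neutral conditions.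

Step 12
Reactants: 17 butenolide tert-butyl ester
Product: 18 (E)-3-(trans-6-isopropyl-1-oxo-1,3,4,5,6,7-hexahydro-2-benzofuran-7-yl)-2-[(triisopropylsilyloxy)methyl]acrylic acid
Conditions: CF3CO2H/CH2Cl2 1:4, 0 °C
Reagents that add atoms: none
Why: Acidolysis of the tert-butyl ester with loss of 2-methylpropene; the primary TIPS ether and the butenolide should survive brief anhydrous acid.

Step 13
Reactants: 16 monomer acid
Product: 19 tert-butyl all-trans-2-{(E)-3-tert-butoxy-3-oxo-2-[(triisopropylsilyloxy)methyl]prop-1-enyl}-3-isopropyl-6-methylidenecyclohexane-1-carboxylate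
Conditions: tert-butyl 2,2,2-trichloroacetimidate (2 equiv), cyclohexane/CH2Cl2, rt
Reagents that add atoms: tert-butyl 2,2,2-trichloroacetimidate, CC(C)(C)OC(=N)C(Cl)(Cl)Cl
Why: Imidate esterification under base-free conditions, so that the β,γ-unsaturated acid should neither epimerise nor move its alkene into conjugation.

Step 14
Reactants: 19 di-tert-butyl ester
Product: 20 tert-butyl 2-{(E)-3-tert-butoxy-3-oxo-2-[(triisopropylsilyloxy)methyl]prop-1-enyl}-6-hydroxy-6-(hydroxymethyl)-3-isopropylcyclohexane-1-carboxylate (ring ester trans to side chain; side chain trans to isopropyl; tertiary OH trans and CH2OH cis to the ring ester)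
Conditions: OsO4 (5 mol%), N-methylmorpholine N-oxide (1.5 equiv), acetone/H2O 4:1, 0 °C → rt
Reagents that add atoms: N-methylmorpholine N-oxide, C[N+]1([O-])CCOCC1; water, O
Why: Upjohn dihydroxylation; OsO4 should choose the electron-richer 1,1-disubstituted alkene over the acrylate and attack from the equatorial face, away from the two syn-axial ring hydrogens, which places the tertiary OH equatorial and the CH2OH axial (cis to the ring ester), while the tert-butyl ester resists lactonisation.

Step 15
Reactants: 20 diol; 18 butenolide acid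
Product: 22 ester of 18 at the primary hydroxyl of 20 (fully protected target), via mixed anhydride 21 (not isolated)
Conditions: 18, 2,4,6-trichlorobenzoyl chloride, Et3N, THF, rt; then 20, DMAP, toluene, rt → 40 °C
Reagents that add atoms: none
Why: Yamaguchi esterification; only the primary hydroxyl should be acylated, the tertiary one being too hindered.

Step 16
Reactants: 22 protected target
Product: 23 diacid bis-TIPS ether (22 without its two tert-butyl groups)
Conditions: CF3CO2H/CH2Cl2 1:3, 0 °C → rt
Reagents that add atoms: none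
Why: Acidolysis of both tert-butyl esters; the tertiary carbinol is flanked by electron-withdrawing groups and should not ionise.

Step 17
Reactants: 23 diacid bis-TIPS ether
Product: 24 CNP0071646.2 (target)
Conditions: HF·pyridine, pyridine/THF, 0 °C → rt
Reagents that add atoms: none
Why: Fluoride-driven cleavage of both TIPS ethers under buffered conditions that should leave the esters, the butenolide and the tertiary alcohol untouched.

**Compound list**
1 | 3-methylbutanal | CC(C)CC=O | starting material
2 | but-3-en-2-one (methyl vinyl ketone) | CC(=O)C=C | starting material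
3 | (R)-2-isopropyl-5-oxohexanal | CC(C)[C@H](C=O)CCC(C)=O | intermediate
4 | (R)-4-isopropylcyclohex-2-en-1-one ((R)-cryptone) | CC(C)[C@H]1CCC(=O)C=C1 | intermediate
5 | bromomagnesium enolate of trans-4-isopropyl-3-vinylcyclohexanone (enolate towards C2) | CC(C)[C@H]1CCC(O[Mg]Br)=C[C@@H]1C=C | intermediate
6 | (2R,3R,4R)-2-(hydroxymethyl)-4-isopropyl-3-vinylcyclohexan-1-one (all-trans) | CC(C)[C@H]1CCC(=O)[C@@H](CO)[C@@H]1C=C | intermediate
7 | (2R,3R,4R)-2-[(tert-butyldimethylsilyloxy)methyl]-4-isopropyl-3-vinylcyclohexan-1-one | CC(C)[C@H]1CCC(=O)[C@@H](CO[Si](C)(C)C(C)(C)C)[C@@H]1C=C | intermediate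
8 | secondary ozonide of 7 (1,2,4-trioxolan-3-yl in place of vinyl) | CC(C)[C@H]1CCC(=O)[C@@H](CO[Si](C)(C)C(C)(C)C)[C@@H]1C1OCOO1 | intermediate
9 | all-trans 2-[(tert-butyldimethylsilyloxy)methyl]-6-isopropyl-3-oxocyclohexane-1-carbaldehyde | CC(C)[C@H]1CCC(=O)[C@@H](CO[Si](C)(C)C(C)(C)C)[C@@H]1C=O | intermediate
10 | tert-butyl (triphenylphosphoranylidene)acetate | CC(C)(C)OC(=O)C=P(c1ccccc1)(c1ccccc1)c1ccccc1 | starting material
11 | [1-tert-butoxy-1-oxo-3-(triisopropylsilyloxy)propan-2-yl]triphenylphosphonium chloride | CC(C)(C)OC(=O)C(CO[Si](C(C)C)(C(C)C)C(C)C)[P+](c1ccccc1)(c1ccccc1)c1ccccc1.[Cl-] | intermediate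
12 | tert-butyl 3-(triisopropylsilyloxy)-2-(triphenylphosphoranylidene)propanoate | CC(C)(C)OC(=O)C(CO[Si](C(C)C)(C(C)C)C(C)C)=P(c1ccccc1)(c1ccccc1)c1ccccc1 | intermediate
13 | tert-butyl (E)-3-{all-trans-2-[(tert-butyldimethylsilyloxy)methyl]-6-isopropyl-3-oxocyclohexyl}-2-[(triisopropylsilyloxy)methyl]acrylate | CC(C)[C@H]1CCC(=O)[C@@H](CO[Si](C)(C)C(C)(C)C)[C@@H]1/C=C(\CO[Si](C(C)C)(C(C)C)C(C)C)C(=O)OC(C)(C)C | intermediate
14 | tert-butyl (E)-3-{all-trans-2-[(tert-butyldimethylsilyloxy)methyl]-6-isopropyl-3-methylidenecyclohexyl}-2-[(triisopropylsilyloxy)methyl]acrylate | CC(C)[C@H]1CCC(=C)[C@@H](CO[Si](C)(C)C(C)(C)C)[C@@H]1/C=C(\CO[Si](C(C)C)(C(C)C)C(C)C)C(=O)OC(C)(C)C | intermediate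
15 | tert-butyl (E)-3-[all-trans-2-(hydroxymethyl)-6-isopropyl-3-methylidenecyclohexyl]-2-[(triisopropylsilyloxy)methyl]acrylate | CC(C)[C@H]1CCC(=C)[C@@H](CO)[C@@H]1/C=C(\CO[Si](C(C)C)(C(C)C)C(C)C)C(=O)OC(C)(C)C | intermediate
16 | all-trans 2-{(E)-3-tert-butoxy-3-oxo-2-[(triisopropylsilyloxy)methyl]prop-1-enyl}-3-isopropyl-6-methylidenecyclohexane-1-carboxylic acid (monomer acid) | CC(C)[C@H]1CCC(=C)[C@@H](C(=O)O)[C@@H]1/C=C(\CO[Si](C(C)C)(C(C)C)C(C)C)C(=O)OC(C)(C)C | intermediate
17 | tert-butyl (E)-3-(trans-6-isopropyl-1-oxo-1,3,4,5,6,7-hexahydro-2-benzofuran-7-yl)-2-[(triisopropylsilyloxy)methyl]acrylate | CC(C)(C)OC(=O)/C(=C/[C@H]1C2=C(CC[C@@H]1C(C)C)COC2=O)CO[Si](C(C)C)(C(C)C)C(C)C | intermediate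
18 | (E)-3-(trans-6-isopropyl-1-oxo-1,3,4,5,6,7-hexahydro-2-benzofuran-7-yl)-2-[(triisopropylsilyloxy)methyl]acrylic acid | OC(=O)/C(=C/[C@H]1C2=C(CC[C@@H]1C(C)C)COC2=O)CO[Si](C(C)C)(C(C)C)C(C)C | intermediate
19 | tert-butyl ester of 16 (di-tert-butyl ester) | CC(C)[C@H]1CCC(=C)[C@@H](C(=O)OC(C)(C)C)[C@@H]1/C=C(\CO[Si](C(C)C)(C(C)C)C(C)C)C(=O)OC(C)(C)C | intermediate
20 | diol of 19: tertiary OH equatorial (trans to ring ester), CH2OH axial (cis to ring ester) | CC(C)[C@H]1CC[C@@](O)(CO)[C@@H](C(=O)OC(C)(C)C)[C@@H]1/C=C(\CO[Si](C(C)C)(C(C)C)C(C)C)C(=O)OC(C)(C)C | intermediate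
21 | mixed 2,4,6-trichlorobenzoic anhydride of 18 | O=C(OC(=O)/C(=C/[C@H]1C2=C(CC[C@@H]1C(C)C)COC2=O)CO[Si](C(C)C)(C(C)C)C(C)C)c1c(Cl)cc(Cl)cc1Cl | intermediate
22 | ester of 18 with the primary hydroxyl of 20 (di-tert-butyl ester, bis-TIPS ether of the target) | CC(C)[C@H]1CC[C@@](O)(COC(=O)/C(=C/[C@H]2C3=C(CC[C@@H]2C(C)C)COC3=O)CO[Si](C(C)C)(C(C)C)C(C)C)[C@@H](C(=O)OC(C)(C)C)[C@@H]1/C=C(\CO[Si](C(C)C)(C(C)C)C(C)C)C(=O)OC(C)(C)C | intermediate
23 | bis-TIPS ether of the target (both carboxylic acids free) | CC(C)[C@H]1CC[C@@](O)(COC(=O)/C(=C/[C@H]2C3=C(CC[C@@H]2C(C)C)COC3=O)CO[Si](C(C)C)(C(C)C)C(C)C)[C@@H](C(=O)O)[C@@H]1/C=C(\CO[Si](C(C)C)(C(C)C)C(C)C)C(=O)O | intermediate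
24 | CNP0071646.2 | CC(C)[C@H]1CC[C@@](O)(COC(=O)/C(=C/[C@H]2C3=C(CC[C@@H]2C(C)C)COC3=O)CO)[C@@H](C(=O)O)[C@@H]1/C=C(\CO)C(=O)O | target

**Totals**
Total step count: 17. Longest linear sequence: 14 steps (steps 1–5, 7–12, 15–17; the branch through steps 13 and 14 is equally long).

**Steps most likely to fail**

Step 11. What may go wrong: migration of the exocyclic double bond into the ring by palladium hydride, allylic acetoxylation in place of lactonisation, or precipitation of the catalyst before turnover. Fallback: setting out from 16, the exocyclic alkene is epoxidised with mCPBA (NaHCO3, CH2Cl2, 0 °C; the acrylate is inert) to the spiro-epoxy acid F1. Warming F1 with Et3N in MeCN lets the carboxylate open the oxirane at its CH2 carbon to the β-hydroxy γ-lactone F2, so the lactone is still closed through the same O–CH2 bond. MsCl/Et3N converts F2 into the tertiary mesylate F3, which with DBU eliminates towards the lactone α-carbon and rejoins the route at 17. The configuration at the oxirane carbon is irrelevant, because that carbon becomes sp2.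

Step 14. What may go wrong: attack of OsO4 from the axial face (wrong carbinol epimer), or acyl transfer of the new primary hydroxyl onto the neighbouring ester (lactonisation). Fallback: setting out from ketone 13, dimethylsulfonium methylide (Me3SI, KN(SiMe3)2, THF, −10 °C) adds its CH2 axially to the ketone (Corey–Chaykovsky; the enoate is much slower) to give the spiro-epoxide F4 with equatorial oxygen. The caesium salt of 18 (Cs2CO3, DMF, 70 °C) opens F4 at CH2 to the tertiary alcohol ester F5. Camphorsulfonic acid in MeOH removes the TBS group to give the primary alcohol F6, and TEMPO/PhI(OAc)2 oxidises it to the acid F7. CF3CO2H as in step 16 removes the remaining tert-butyl group and rejoins the route at 23.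

Step 7. What may go wrong: slow olefination of the hindered aldehyde, loss of silanolate from the ylide by β-elimination on heating, and erosion of the alkene geometry. Fallback: setting out from 10 and 9, bromination of 10 (Br2, CH2Cl2, −20 °C; then aq. NaOH) gives the bromo ylide F8. Wittig reaction of F8 with 9 (CH2Cl2, rt) should give the (Z)-α-bromo enoate F9, with the ester trans to the ring. Stille coupling with Bu3SnCH2OH (Pd(PPh3)4, dioxane, 90 °C) replaces bromine by CH2OH with retention to give the hydroxymethyl enoate F10, and iPr3SiCl/imidazole then rejoins the route at 13.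

**Further compounds**
F1 | step 11 | spiro-epoxy acid: oxirane of 16 at the former exocyclic alkene (either epimer at the spiro carbon) | CC(C)[C@H]1CCC2(CO2)[C@@H](C(=O)O)[C@@H]1/C=C(\CO[Si](C(C)C)(C(C)C)C(C)C)C(=O)OC(C)(C)C
F2 | step 11 | β-hydroxy γ-lactone: 3a-hydroxy-octahydro-2-benzofuran-1-one core carrying the side chain at C7 and isopropyl at C6 (either epimer at C3a) | CC(C)[C@H]1CCC2(O)COC(=O)[C@H]2[C@@H]1/C=C(\CO[Si](C(C)C)(C(C)C)C(C)C)C(=O)OC(C)(C)C
F3 | step 11 | tertiary mesylate of F2 | CC(C)[C@H]1CCC2(OS(C)(=O)=O)COC(=O)[C@H]2[C@@H]1/C=C(\CO[Si](C(C)C)(C(C)C)C(C)C)C(=O)OC(C)(C)C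
F4 | step 14 | spiro-epoxide of ketone 13 (oxirane oxygen equatorial, CH2 axial) | CC(C)[C@H]1CC[C@@]2(CO2)[C@@H](CO[Si](C)(C)C(C)(C)C)[C@@H]1/C=C(\CO[Si](C(C)C)(C(C)C)C(C)C)C(=O)OC(C)(C)C
F5 | step 14 | tertiary alcohol ester from opening of F4 by the carboxylate of 18 (ring CH2OTBS in place of the ring carboxyl) | CC(C)[C@H]1CC[C@@](O)(COC(=O)/C(=C/[C@H]2C3=C(CC[C@@H]2C(C)C)COC3=O)CO[Si](C(C)C)(C(C)C)C(C)C)[C@@H](CO[Si](C)(C)C(C)(C)C)[C@@H]1/C=C(\CO[Si](C(C)C)(C(C)C)C(C)C)C(=O)OC(C)(C)C
F6 | step 14 | primary alcohol from F5 (TBS removed) | CC(C)[C@H]1CC[C@@](O)(COC(=O)/C(=C/[C@H]2C3=C(CC[C@@H]2C(C)C)COC3=O)CO[Si](C(C)C)(C(C)C)C(C)C)[C@@H](CO)[C@@H]1/C=C(\CO[Si](C(C)C)(C(C)C)C(C)C)C(=O)OC(C)(C)C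
F7 | step 14 | ring carboxylic acid from F6 (side-chain tert-butyl ester still in place) | CC(C)[C@H]1CC[C@@](O)(COC(=O)/C(=C/[C@H]2C3=C(CC[C@@H]2C(C)C)COC3=O)CO[Si](C(C)C)(C(C)C)C(C)C)[C@@H](C(=O)O)[C@@H]1/C=C(\CO[Si](C(C)C)(C(C)C)C(C)C)C(=O)OC(C)(C)C
F8 | step 7 | tert-butyl bromo(triphenylphosphoranylidene)acetate | CC(C)(C)OC(=O)C(Br)=P(c1ccccc1)(c1ccccc1)c1ccccc1
F9 | step 7 | tert-butyl (Z)-2-bromo-3-{all-trans-2-[(tert-butyldimethylsilyloxy)methyl]-6-isopropyl-3-oxocyclohexyl}acrylate | CC(C)[C@H]1CCC(=O)[C@@H](CO[Si](C)(C)C(C)(C)C)[C@@H]1/C=C(\Br)C(=O)OC(C)(C)C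
F10 | step 7 | tert-butyl (E)-3-{all-trans-2-[(tert-butyldimethylsilyloxy)methyl]-6-isopropyl-3-oxocyclohexyl}-2-(hydroxymethyl)acrylate | CC(C)[C@H]1CCC(=O)[C@@H](CO[Si](C)(C)C(C)(C)C)[C@@H]1/C=C(\CO)C(=O)OC(C)(C)C
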